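**Retrosynthetic overview**
1. Hypothamnolic acid 23 comes from global hydrogenolysis of a tribenzyl depside acid 22, whose ring A carboxyl is made by chlorite oxidation of a formyl group after the depside bond is in place.
2. The depside C–O bond is disconnected to ring A acid 9 (3-formyl-2-hydroxy-4-methoxy-6-methylbenzoic acid) and ring B phenol 19 (5-OH free, all other acidic groups benzylated).
3. The ring B 5-OH comes from a 5-formyl group by Baeyer–Villiger oxidation; both formyl groups are introduced by Rieche formylation of resorcinol esters.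
4. Each benzene ring is built as a cyclohexane-1,3-dione by intermolecular Michael addition of a β-keto ester to methyl crotonate followed by Dieckmann (Claisen) closure, then aromatised with Br2 and debrominated.
5. Order: ring A (steps 1–6), ring B (steps 7–13), union and end game (steps 14–16).

Assumption: the target has no stereocentre, so the compound asked for is the achiral molecule itself; the stereocentres of 3, 4, 11 and 12 form as mixtures and are erased on aromatisation.

**Route**

Step 1
Reactants: 1 methyl acetoacetate; 2 methyl (E)-but-2-enoate (methyl crotonate)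
Product: 4 methyl 6-methyl-2,4-dioxocyclohexane-1-carboxylate, via Michael adduct 3 (not isolated)
Conditions: NaOMe (1.1 equiv), MeOH, reflux; then cold dilute aq. HCl
Reagents that add atoms: none
Why: Intermolecular Michael addition of the enolate of 1 to the β-carbon of 2 forms the key C–C bond, and the methyl-ketone enolate of 3 then closes the ring by Dieckmann (Claisen) condensation, driven by the stabilised 1,3-dione enolate; the two new stereocentres are uncontrolled and disappear in step 2.

Step 2
Reactants: 4 methyl 6-methyl-2,4-dioxocyclohexane-1-carboxylate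
Product: 5 methyl 3,5-dibromo-2,4-dihydroxy-6-methylbenzoate
Conditions: Br2 (3.0 equiv), AcOH, 15–25 °C
Reagents that add atoms: bromine, BrBr
Why: α-Bromination and dehydrobromination of the enolised dione aromatises the ring, and the resulting resorcinol is brominated at both free positions (electrophilic aromatic substitution), the classical halogenative aromatisation to orsellinates.

Step 3
Reactants: 5 methyl 3,5-dibromo-2,4-dihydroxy-6-methylbenzoate
Product: 6 methyl 2,4-dihydroxy-6-methylbenzoate (methyl orsellinate)
Conditions: H2 (1 atm), 10% Pd/C, NaOAc (2.2 equiv), MeOH, rt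
Reagents that add atoms: none
Why: Catalytic hydrogenolysis of both aryl C–Br bonds is fast next to phenolic OH and leaves the ester and ring untouched.

Step 4
Reactants: 6 methyl 2,4-dihydroxy-6-methylbenzoate
Product: 7 methyl 3-formyl-2,4-dihydroxy-6-methylbenzoate (methyl haematommate)
Conditions: Cl2CHOMe (1.5 equiv), TiCl4 (3 equiv), DCM, −10 to 20 °C; then ice/1 M HCl; separate from the minor 5-formyl isomer by chromatography and crystallisation
Reagents that add atoms: dichloromethyl methyl ether, COC(Cl)Cl; water, O
Why: Rieche formylation, in which TiCl4 bound to both flanking phenolic oxygens delivers the electrophile to C3 between them, the position doubly ortho-activated and remote from the 6-methyl group.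

Step 5
Reactants: 7 methyl 3-formyl-2,4-dihydroxy-6-methylbenzoate
Product: 8 methyl 3-formyl-2-hydroxy-4-methoxy-6-methylbenzoate
Conditions: MeI (1.05 equiv), K2CO3 (1.1 equiv), acetone, reflux
Reagents that add atoms: iodomethane, CI
Why: Williamson O-methylation occurs at the less hindered 4-OH, because the 2-OH is locked between the ester and formyl carbonyls by chelation and steric crowding.

Step 6
Reactants: 8 methyl 3-formyl-2-hydroxy-4-methoxy-6-methylbenzoate
Product: 9 3-formyl-2-hydroxy-4-methoxy-6-methylbenzoic acid
Conditions: conc. H2SO4, 0 to 20 °C, 1–2 h; pour onto ice, filter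
Reagents that add atoms: water, O
Why: Newman-type hydrolysis of a di-ortho-substituted, electron-rich benzoate through its acylium ion, which avoids hot alkali and so spares the aldehyde and the aryl methyl ether.

Step 7
Reactants: 10 methyl 3-oxopentanoate; 2 methyl (E)-but-2-enoate
Product: 12 methyl 3,6-dimethyl-2,4-dioxocyclohexane-1-carboxylate, via Michael adduct 11 (not isolated)
Conditions: NaOMe (1.1 equiv), MeOH, reflux; then cold dilute aq. HCl
Reagents that add atoms: none
Why: The same intermolecular Michael addition and Dieckmann (Claisen) closure as step 1, with the ethyl-ketone CH2 as the Claisen nucleophile so that the future C3 methyl group is built in; stereocentres are uncontrolled and are lost in step 8.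

Step 8
Reactants: 12 methyl 3,6-dimethyl-2,4-dioxocyclohexane-1-carboxylate
Product: 13 methyl 5-bromo-2,4-dihydroxy-3,6-dimethylbenzoate
Conditions: Br2 (2.05 equiv), AcOH, rt then 50 °C
Reagents that add atoms: bromine, BrBr
Why: Bromination at the β-keto ester carbon and dehydrobromination aromatises the ring, and the second equivalent brominates the only free ring position (halogenative aromatisation followed by electrophilic aromatic substitution).

Step 9
Reactants: 13 methyl 5-bromo-2,4-dihydroxy-3,6-dimethylbenzoate
Product: 14 methyl 2,4-dihydroxy-3,6-dimethylbenzoate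
Conditions: H2 (1 atm), 10% Pd/C, NaOAc (1.1 equiv), MeOH, rt
Reagents that add atoms: none
Why: Catalytic hydrogenolysis of the aryl bromide, as in step 3.

Step 10
Reactants: 14 methyl 2,4-dihydroxy-3,6-dimethylbenzoate
Product: 15 methyl 5-formyl-2,4-dihydroxy-3,6-dimethylbenzoate
Conditions: Cl2CHOMe (1.5 equiv), TiCl4 (3 equiv), DCM, 0 to 20 °C; then ice/1 M HCl
Reagents that add atoms: dichloromethyl methyl ether, COC(Cl)Cl; water, O
Why: Rieche formylation at the single remaining ring position (ortho to the 4-OH, para to the 2-OH), so no regiochemical question arises.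

Step 11
Reactants: 15 methyl 5-formyl-2,4-dihydroxy-3,6-dimethylbenzoate
Product: 16 5-formyl-2,4-dihydroxy-3,6-dimethylbenzoic acid
Conditions: conc. H2SO4, 0 to 20 °C, 1 h; pour onto ice, filter cold
Reagents that add atoms: water, O
Why: Newman-type acylium hydrolysis of the hindered ester; the ring is fully substituted so it cannot be sulfonated, and the cold work-up avoids decarboxylation.

Step 12
Reactants: 16 5-formyl-2,4-dihydroxy-3,6-dimethylbenzoic acid
Product: 17 benzyl 2,4-bis(benzyloxy)-5-formyl-3,6-dimethylbenzoate
Conditions: BnBr (3.6 equiv), K2CO3 (4 equiv), DMF, 60 °C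
Reagents that add atoms: benzyl bromide, BrCc1ccccc1
Why: Exhaustive Williamson-type O-alkylation of the carboxylate and both phenoxides in a dipolar aprotic solvent installs three groups that all leave in the final hydrogenolysis.

Step 13
Reactants: 17 benzyl 2,4-bis(benzyloxy)-5-formyl-3,6-dimethylbenzoate
Product: 19 benzyl 2,4-bis(benzyloxy)-5-hydroxy-3,6-dimethylbenzoate, via aryl formate 18 (not isolated)
Conditions: mCPBA (1.5 equiv), DCM, rt; then MeOH, Et3N (cat.), rt
Reagents that add atoms: 3-chloroperoxybenzoic acid (mCPBA), OOC(=O)c1cccc(Cl)c1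
Why: Baeyer–Villiger (Dakin-type) oxidation, in which the electron-rich aryl group with ortho and para alkoxy substituents migrates to give formate 18; mild methanolysis then frees the only unprotected phenol, exactly at C5.

Step 14
Reactants: 9 3-formyl-2-hydroxy-4-methoxy-6-methylbenzoic acid; 19 benzyl 2,4-bis(benzyloxy)-5-hydroxy-3,6-dimethylbenzoate
Product: 21 benzyl 2,4-bis(benzyloxy)-5-[(3-formyl-2-hydroxy-4-methoxy-6-methylbenzoyl)oxy]-3,6-dimethylbenzoate, via mixed trifluoroacetic anhydride 20 (not isolated)
Conditions: TFAA (2 equiv), toluene, 20 °C; aq. NaHCO3 work-up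
Reagents that add atoms: none
Why: Depside esterification through the mixed trifluoroacetic anhydride, whose electron-rich di-ortho-substituted aroyl group reacts with acylium character and so tolerates the hindered phenol, while the chelated 2-OH of 9 stays unacylated.

Step 15
Reactants: 21 benzyl 2,4-bis(benzyloxy)-5-[(3-formyl-2-hydroxy-4-methoxy-6-methylbenzoyl)oxy]-3,6-dimethylbenzoate
Product: 22 3-({2,4-bis(benzyloxy)-5-[(benzyloxy)carbonyl]-3,6-dimethylphenoxy}carbonyl)-2-hydroxy-6-methoxy-4-methylbenzoic acid
Conditions: NaClO2 (1.5 equiv), NaH2PO4 (1.5 equiv), 2-methyl-2-butene (10 equiv), t-BuOH/THF/H2O, rt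
Reagents that add atoms: sodium chlorite (NaClO2), [Na+].[O-]Cl=O
Why: Pinnick (Lindgren) oxidation converts the aryl aldehyde into the acid under near-neutral conditions that spare the depside ester and benzyl groups, with the alkene scavenging HOCl to prevent ring chlorination.

Step 16
Reactants: 22 3-({2,4-bis(benzyloxy)-5-[(benzyloxy)carbonyl]-3,6-dimethylphenoxy}carbonyl)-2-hydroxy-6-methoxy-4-methylbenzoic acid
Product: 23 hypothamnolic acid
Conditions: H2 (1 atm), 10% Pd/C, EtOAc, rt
Reagents that add atoms: none
Why: Catalytic hydrogenolysis removes the benzyl ester and both benzyl ethers under neutral conditions, leaving the aryl depside ester, the methyl ether and both carboxylic acids intact.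

**Compound list**
1 | methyl acetoacetate | CC(=O)CC(=O)OC | starting material
2 | methyl (E)-but-2-enoate (methyl crotonate) | C/C=C/C(=O)OC | starting material
3 | dimethyl 2-acetyl-3-methylpentanedioate (Michael adduct, stereoisomer mixture) | COC(=O)CC(C)C(C(C)=O)C(=O)OC | intermediate
4 | methyl 6-methyl-2,4-dioxocyclohexane-1-carboxylate (stereoisomer mixture, enolised) | COC(=O)C1C(C)CC(=O)CC1=O | intermediate
5 | methyl 3,5-dibromo-2,4-dihydroxy-6-methylbenzoate | COC(=O)c1c(C)c(Br)c(O)c(Br)c1O | intermediate
6 | methyl 2,4-dihydroxy-6-methylbenzoate (methyl orsellinate) | COC(=O)c1c(C)cc(O)cc1O | intermediate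
7 | methyl 3-formyl-2,4-dihydroxy-6-methylbenzoate | COC(=O)c1c(C)cc(O)c(C=O)c1O | intermediate
8 | methyl 3-formyl-2-hydroxy-4-methoxy-6-methylbenzoate | COC(=O)c1c(C)cc(OC)c(C=O)c1O | intermediate
9 | 3-formyl-2-hydroxy-4-methoxy-6-methylbenzoic acid | Cc1cc(OC)c(C=O)c(O)c1C(=O)O | intermediate
10 | methyl 3-oxopentanoate | CCC(=O)CC(=O)OC | starting material
11 | dimethyl 3-methyl-2-propanoylpentanedioate (Michael adduct, stereoisomer mixture) | CCC(=O)C(C(=O)OC)C(C)CC(=O)OC | intermediate
12 | methyl 3,6-dimethyl-2,4-dioxocyclohexane-1-carboxylate (stereoisomer mixture, enolised) | COC(=O)C1C(C)CC(=O)C(C)C1=O | intermediate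
13 | methyl 5-bromo-2,4-dihydroxy-3,6-dimethylbenzoate | COC(=O)c1c(C)c(Br)c(O)c(C)c1O | intermediate
14 | methyl 2,4-dihydroxy-3,6-dimethylbenzoate | COC(=O)c1c(C)cc(O)c(C)c1O | intermediate
15 | methyl 5-formyl-2,4-dihydroxy-3,6-dimethylbenzoate | COC(=O)c1c(C)c(C=O)c(O)c(C)c1O | intermediate
16 | 5-formyl-2,4-dihydroxy-3,6-dimethylbenzoic acid | Cc1c(C=O)c(O)c(C)c(O)c1C(=O)O | intermediate
17 | benzyl 2,4-bis(benzyloxy)-5-formyl-3,6-dimethylbenzoate | Cc1c(C=O)c(OCc2ccccc2)c(C)c(OCc2ccccc2)c1C(=O)OCc1ccccc1 | intermediate
18 | benzyl 2,4-bis(benzyloxy)-5-(formyloxy)-3,6-dimethylbenzoate | Cc1c(OC=O)c(OCc2ccccc2)c(C)c(OCc2ccccc2)c1C(=O)OCc1ccccc1 | intermediate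
19 | benzyl 2,4-bis(benzyloxy)-5-hydroxy-3,6-dimethylbenzoate | Cc1c(O)c(OCc2ccccc2)c(C)c(OCc2ccccc2)c1C(=O)OCc1ccccc1 | intermediate
20 | 3-formyl-2-hydroxy-4-methoxy-6-methylbenzoic trifluoroacetic anhydride | Cc1cc(OC)c(C=O)c(O)c1C(=O)OC(=O)C(F)(F)F | intermediate
21 | benzyl 2,4-bis(benzyloxy)-5-[(3-formyl-2-hydroxy-4-methoxy-6-methylbenzoyl)oxy]-3,6-dimethylbenzoate | Cc1cc(OC)c(C=O)c(O)c1C(=O)Oc1c(C)c(C(=O)OCc2ccccc2)c(OCc2ccccc2)c(C)c1OCc1ccccc1 | intermediate
22 | 3-({2,4-bis(benzyloxy)-5-[(benzyloxy)carbonyl]-3,6-dimethylphenoxy}carbonyl)-2-hydroxy-6-methoxy-4-methylbenzoic acid | Cc1cc(OC)c(C(=O)O)c(O)c1C(=O)Oc1c(C)c(C(=O)OCc2ccccc2)c(OCc2ccccc2)c(C)c1OCc1ccccc1 | intermediate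
23 | hypothamnolic acid | COc1cc(C)c(C(=O)Oc2c(C)c(C(=O)O)c(O)c(C)c2O)c(O)c1C(=O)O | target

**Totals**
Total step count: 16. Longest linear sequence: 10 steps (steps 7–13, then 14–16).

**Steps most likely to fail, with fallbacks**

Step 14 is the most exposed, because a di-ortho-substituted acid carrying a free 2-OH has to acylate a phenol flanked by a benzyloxy and a methyl group. The fallback sets out from 9 and changes the acyl donor. Condensation of 9 with acetone (TFAA, TFA, rt) gives 8-formyl-7-methoxy-2,2,5-trimethyl-4H-1,3-benzodioxin-4-one F1, an activated and internally protected salicylate. Treating F1 with the sodium phenoxide of 19 (NaH, THF, 0 °C to rt) opens the dioxinone at its carbonyl with loss of acetone and gives the depside directly, coming back to the route at 21.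

Step 4 can give too much of the 5-formyl isomer, and step 5 then depends on mono-methylation of the right hydroxyl. The fallback sets out from 6 and reverses the order. Methylation of 6 (MeI 1.05 equiv, K2CO3, acetone), which touches only the non-chelated 4-OH, gives methyl 2-hydroxy-4-methoxy-6-methylbenzoate F2. An ortho-specific magnesium phenoxide formylation (MgCl2, Et3N, paraformaldehyde, MeCN, reflux) can then only reach C3, the one free position ortho to the remaining OH, and comes back to the route at 8.

Step 8 may stall at a 3-bromo-3-methyl dione that cannot eliminate HBr directly. The fallback sets out from 7 of the ring A branch and makes the C3 methyl group by reduction instead of by ring construction. NaBH4 (MeOH, 0 °C) reduces the aldehyde to methyl 2,4-dihydroxy-3-(hydroxymethyl)-6-methylbenzoate F3. Ionic hydrogenation (Et3SiH, TFA, DCM) through the ortho-quinone methide then gives the methyl compound, coming back to the route at 14 and bypassing 12 and 13.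

**Further compounds**
F1 | step 14 | 8-formyl-7-methoxy-2,2,5-trimethyl-4H-1,3-benzodioxin-4-one | CC1(C)OC(=O)c2c(C)cc(OC)c(C=O)c2O1
F2 | step 4 | methyl 2-hydroxy-4-methoxy-6-methylbenzoate | COC(=O)c1c(C)cc(OC)cc1O
F3 | step 8 | methyl 2,4-dihydroxy-3-(hydroxymethyl)-6-methylbenzoate | COC(=O)c1c(C)cc(O)c(CO)c1O
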